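**Plan**

Locants follow the Stemona convention: pyrrole C1, C2, C3, N4; azepane C5–C8, C9, C9a; cyclohexane C9a–C1–C12–C11–C10–C9 (ethyl on C10); fused lactone O–C11, C12, C13 (CH3 = C15), C14 (C=O); side lactone C18 (on C3), C19, C20 (CH3), C21.
Retrosynthesis: cut the side lactone (C18–O, C3–C18) back to a C3 ester; undo the O–C11 bond together with the C1–C12 bond (ring contraction to a cyclopentane-fused β-lactone whose C11 is bound to C1); cut the β-lactone at C12–C13 (aldol); cut the cyclopentene at C9–C10 and C1–C11 and the azepane at C9–C9a.
Forward: pyrrole → azepane and cyclopentene in one acid cascade → all-cis cyclopentane → β-lactone → one ring expansion that gives the cyclohexane and the γ-lactone together → side lactone.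
Stereochemistry: H-9, H-10 and H-11 become all-cis by hydrogenation opposite the azepane; C12 and C13 come from an Evans syn-aldol, which also resolves the racemic core; C11 and C12 then react with stereospecific inversion in the ring expansion; C18 comes from a Corey–Bakshi–Shibata reduction and C20 from enantiopure bromide 17.
Enabling feature: pyrrole carbon C1 sits next to C11 and its π-electrons can bridge C11 and C12, so C1 can slide from C11 to C12 while the lactone oxygen slides from C12 to C11; the all-cis array is therefore built on a cyclopenta[b]pyrrole, which cannot aromatise as a partly unsaturated tetrahydroindole would.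

Key step: step 8

Remark on the chemistry: step 2 gives racemic 7, so 7, 8 and 9 are racemates drawn as the enantiomer that is carried on; the auxiliary-controlled aldol of step 5 turns the two enantiomers of 9 into separable diastereomers, and only 11 is advanced.

Step 1
Reactants: 1 methyl 1H-pyrrole-2-carboxylate; 2 2-(4-bromobutyl)-1,3-dioxolane
Product: 3 methyl 1-[4-(1,3-dioxolan-2-yl)butyl]-1H-pyrrole-2-carboxylate
Conditions: NaH, DMF, 0 → 25 °C
Reagents that add atoms: none
Why: The acidic N–H of the 2-acylpyrrole is deprotonated and the pyrrolide is alkylated at nitrogen by the primary bromide (SN2 N-alkylation), no stereocentre being formed.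

Step 2
Reactants: 3 methyl 1-[4-(1,3-dioxolan-2-yl)butyl]-1H-pyrrole-2-carboxylate; 4 ethyl 2-oxopentanoate
Product: 7 cyclopentene diester (racemic), via vinylpyrrole 5 (not isolated), via keto ester adduct 6 (not isolated)
Conditions: CF3SO3H (0.2 equiv), (CH2Cl)2, 0 → 25 °C; then 4 (3 equiv), 4 Å molecular sieves, 60 °C
Reagents that add atoms: none
Why: Proposed new method: the acid opens the dioxolane to an oxocarbenium ion that the free α-carbon of the pyrrole (the only ring position the tether reaches) attacks to close the seven-membered ring, loss of ethylene glycol gives vinylpyrrole 5, protonation of 5 at C8 regenerates the 2-azafulvenium ion, the enol of 4 adds at C9 to give 6, and the pyrrole β-carbon C1 then attacks the activated ketone with loss of water to the conjugated cyclopentene, C9 being formed racemic; the closest known reaction type is the Brønsted-acid formal [3+2] annulation of 2-indolylcarbinol-derived cations with enolisable 1,3-dicarbonyl compounds followed by Friedel–Crafts cyclodehydration.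

Step 3
Reactants: 7 cyclopentene diester (racemic)
Product: 8 all-cis cyclopentane diester (racemic)
Conditions: H2 (30 bar), 10% Pd/C, EtOAc, 40 °C
Reagents that add atoms: none
Why: Heterogeneous syn-hydrogenation of the tetrasubstituted alkene should deliver both hydrogens to the face opposite C8 and C7 of the azepane, which cover one face of the nearly flat cyclopenta[b]pyrrole, so H-10 and H-11 end cis to H-9 and the ethyl and ester groups cis to each other.

Step 4
Reactants: 8 all-cis cyclopentane diester (racemic)
Product: 9 all-cis aldehyde (racemic)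
Conditions: iBu2AlH (1.05 equiv), CH2Cl2, −78 °C; aqueous potassium sodium tartrate at 0 °C; used at once
Reagents that add atoms: none
Why: Partial reduction with iBu2AlH stops at the aluminium hemiacetal of the more electrophilic aliphatic ester (the pyrrole ester is a vinylogous carbamate), and the cold, neutral work-up with immediate use should keep the epimerisable C11 centre.

Step 5
Reactants: 9 all-cis aldehyde (racemic); 10 (S)-4-benzyl-3-propanoyl-1,3-oxazolidin-2-one
Product: 11 syn-aldol adduct
Conditions: 10, Bu2BOTf, iPr2NEt, CH2Cl2, −78 → 0 °C; then 9, −78 °C; pH 7 buffer, MeOH, H2O2, 0 °C; chromatography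
Reagents that add atoms: none
Why: Evans syn-aldol: the (Z)-boron enolate of 10 adds through a closed chair transition state in which the auxiliary alone fixes both new centres as (12R,13S), so each enantiomer of 9 gives one diastereomer, and the adduct of (9S,10R,11R)-9 is separated and carried on as 11.

Step 6
Reactants: 11 syn-aldol adduct
Product: 12 β-hydroxy acid
Conditions: LiOH, H2O2, THF/H2O, 0 °C; aqueous Na2SO3; then 1 M HCl to pH 3
Reagents that add atoms: hydrogen peroxide, OO
Why: Hydroperoxide, more nucleophilic and less basic than hydroxide, attacks the exocyclic imide carbonyl (Evans auxiliary hydrolysis), which should free the acid without retro-aldol or epimerisation and leave the pyrrole ester untouched.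

Step 7
Reactants: 12 β-hydroxy acid
Product: 13 cis β-lactone
Conditions: PhSO2Cl, pyridine, 0 → 4 °C
Reagents that add atoms: none
Why: Carboxyl activation as the mixed sulfonic anhydride lets the C12 hydroxyl attack the acyl carbon (β-lactonisation with retention at C12 and C13), so the syn acid should give the cis β-lactone.

Step 8
Reactants: 13 cis β-lactone
Product: 14 tetracyclic lactone methyl ester
Conditions: MgBr2·OEt2 (1.5 equiv), CH2Cl2, 0 → 25 °C
Reagents that add atoms: none
Why: MgBr2 binds the lactone carbonyl and weakens the C12–O bond; as it ionises, C1 of the pyrrole, placed anti-periplanar to that bond by rotation about C11–C12, bridges C11 and C12 (spiro-cyclopropane aza-phenonium ion) and ends on C12 while the carboxylate oxygen moves from C12 to C11, a concerted double 1,2-shift (dyotropic rearrangement of Wagner–Meerwein type). The closest known reaction type is the Lewis-acid dyotropic ring expansion of β-lactones to γ-lactones with 1,2-shift of an aryl group. The γ-lactone ring closes by backside attack of the carboxylate oxygen on C11 (enlargement of the four-membered to the five-membered lactone, the oxygen never leaving the molecule), and the cyclohexane arises because the shift of C1 inserts C12 into the cyclopentane (five- to six-membered ring). Both migrations are anti, so C11 and C12 react with inversion: the cis (12R,13S) β-lactone on the all-cis cyclopentane should give the cis-fused lactone with H-11 and H-12 on the face of H-9 and H-10 and with C15 cis to C1, while C9, C10 and C13 are untouched. The step needs migration of C1 in preference to H-11 or C10; C1 is a π-nucleophilic pyrrole β-carbon that is only meta to the C3 ester and is the one group that can assist ionisation by bridging, and return of the carboxylate to C11 (five-membered ring) is favoured over return to C12 (four-membered ring).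

Step 9
Reactants: 14 tetracyclic lactone methyl ester
Product: 16 tetracyclic lactone carboxylic acid, via hydroxy diacid 15 (not isolated)
Conditions: LiOH, THF/MeOH/H2O, 45 °C; then 1 M HCl to pH 3, 25 °C
Reagents that add atoms: lithium hydroxide, [Li+].[OH-]
Why: Saponification of the pyrrole methyl ester also opens the γ-lactone to the carboxylate of 15 (which cannot enolise at C13), and mild acidification should re-close the lactone by acyl substitution without breaking the C11–O bond.

Step 10
Reactants: 16 tetracyclic lactone carboxylic acid; 17 methyl (R)-3-bromo-2-methylpropanoate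
Product: 20 keto ester, via acid chloride 18 (not isolated), via organozinc 19 (not isolated)
Conditions: (COCl)2, DMF (cat.), CH2Cl2, 0 °C; then 19 [from 17, Zn, LiCl, THF, 45 °C], Pd(PPh3)4 (5 mol%), THF, 0 → 25 °C
Reagents that add atoms: none
Why: Negishi acylation: the acid chloride adds oxidatively to zerovalent palladium, the alkylzinc bromide 19 (zinc insertion into 17, the stereocentre β to zinc being untouched) transmetalates and reductive elimination gives the ketone, the organozinc leaving lactone and esters intact.

Step 11
Reactants: 20 keto ester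
Product: 22 epibisdehydroneotuberostemonine J, via hydroxy ester 21 (not isolated)
Conditions: (S)-2-methyl-CBS-oxazaborolidine (0.2 equiv), BH3·SMe2, THF, −20 °C; MeOH; then DBU (0.2 equiv), toluene, 40 °C
Reagents that add atoms: none
Why: Corey–Bakshi–Shibata reduction: the ketone binds the (S)-oxazaborolidine–borane complex with the pyrrolyl group as the large substituent, so hydride should be delivered to the face that gives the (18R) carbinol, and hydroxy ester 21 then closes to the trans lactone by base-catalysed acyl substitution, without acid that would ionise C18–O and without touching C20.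

**Compound list**

1 | methyl 1H-pyrrole-2-carboxylate | COC(=O)c1ccc[nH]1 | starting material
2 | 2-(4-bromobutyl)-1,3-dioxolane | BrCCCCC1OCCO1 | starting material
3 | methyl 1-[4-(1,3-dioxolan-2-yl)butyl]-1H-pyrrole-2-carboxylate | COC(=O)c1cccn1CCCCC1OCCO1 | intermediate
4 | ethyl 2-oxopentanoate | CCCC(=O)C(=O)OCC | starting material
5 | methyl 6,7-dihydro-5H-pyrrolo[1,2-a]azepine-3-carboxylate (C8=C9 alkene) | COC(=O)c1ccc2C=CCCCn12 | intermediate
6 | ethyl 3-[3-(methoxycarbonyl)-6,7,8,9-tetrahydro-5H-pyrrolo[1,2-a]azepin-9-yl]-2-oxopentanoate (racemic, both diastereomers) | CCC(C(=O)C(=O)OCC)C1CCCCn2c1ccc2C(=O)OC | intermediate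
7 | cyclopentene diester: methyl 6,7,8,9-tetrahydro-5H-pyrrolo[1,2-a]azepine-3-carboxylate whose C9 and C1 are bridged by C10(ethyl)=C11(CO2Et), ring C9–C10=C11–C1–C9a; racemic, (9S) drawn | CCC1=C(C(=O)OCC)c2cc(C(=O)OC)n3c2[C@H]1CCCC3 | intermediate
8 | all-cis cyclopentane diester: 7 with C10–C11 saturated, H-9, H-10 and H-11 on one face; racemic, (9S,10R,11R) drawn | CC[C@H]1[C@@H](C(=O)OCC)c2cc(C(=O)OC)n3c2[C@H]1CCCC3 | intermediate
9 | all-cis aldehyde: 8 with CHO in place of CO2Et on C11; racemic, (9S,10R,11R) drawn | CC[C@H]1[C@@H](C=O)c2cc(C(=O)OC)n3c2[C@H]1CCCC3 | intermediate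
10 | (S)-4-benzyl-3-propanoyl-1,3-oxazolidin-2-one | CCC(=O)N1[C@@H](Cc2ccccc2)COC1=O | starting material
11 | syn-aldol adduct: (S)-4-benzyl-3-[(2S,3R)-3-hydroxy-2-methylpropanoyl]oxazolidin-2-one carrying C11 of the (9S,10R,11R) tricycle on its C3, that is (12R)-carbinol and (13S)-methyl | CC[C@H]1[C@@H]([C@@H](O)[C@H](C)C(=O)N4[C@@H](Cc5ccccc5)COC4=O)c2cc(C(=O)OC)n3c2[C@H]1CCCC3 | intermediate
12 | (12R,13S) β-hydroxy acid of the (9S,10R,11R) tricycle | CC[C@H]1[C@@H]([C@@H](O)[C@H](C)C(=O)O)c2cc(C(=O)OC)n3c2[C@H]1CCCC3 | intermediate
13 | cis β-lactone: (3S,4R)-3-methyl-4-substituted oxetan-2-one bound through its C4 (= C12) to C11 of the (9S,10R,11R) tricycle | CC[C@H]1[C@@H]([C@H]2OC(=O)[C@H]2C)c2cc(C(=O)OC)n3c2[C@H]1CCCC3 | intermediate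
14 | tetracyclic lactone methyl ester: (9S,10R,11R,12S,13S) core of the target with CO2Me on C3 | CC[C@H]1[C@H]2OC(=O)[C@@H](C)[C@H]2c2cc(C(=O)OC)n3c2[C@H]1CCCC3 | intermediate
15 | hydroxy diacid: 14 with the lactone opened (C11–OH, C14 acid) and the C3 ester hydrolysed | CC[C@H]1[C@@H](O)[C@@H]([C@H](C)C(=O)O)c2cc(C(=O)O)n3c2[C@H]1CCCC3 | intermediate
16 | tetracyclic lactone carboxylic acid: 14 with CO2H on C3 | CC[C@H]1[C@H]2OC(=O)[C@@H](C)[C@H]2c2cc(C(=O)O)n3c2[C@H]1CCCC3 | intermediate
17 | methyl (R)-3-bromo-2-methylpropanoate | COC(=O)[C@@H](C)CBr | starting material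
18 | acid chloride of 16 | CC[C@H]1[C@H]2OC(=O)[C@@H](C)[C@H]2c2cc(C(=O)Cl)n3c2[C@H]1CCCC3 | intermediate
19 | (R)-(3-methoxy-2-methyl-3-oxopropyl)zinc bromide | COC(=O)[C@@H](C)C[Zn]Br | intermediate
20 | keto ester: methyl (S)-2-methyl-4-oxobutanoate whose C4 carbonyl is bound to C3 of the tetracyclic lactone | CC[C@H]1[C@H]2OC(=O)[C@@H](C)[C@H]2c2cc(C(=O)C[C@H](C)C(=O)OC)n3c2[C@H]1CCCC3 | intermediate
21 | hydroxy ester: 20 reduced to the (18R) carbinol | CC[C@H]1[C@H]2OC(=O)[C@@H](C)[C@H]2c2cc([C@H](O)C[C@H](C)C(=O)OC)n3c2[C@H]1CCCC3 | intermediate
22 | epibisdehydroneotuberostemonine J, (9S,10R,11R,12S,13S,18R,20S) | CC[C@H]1[C@H]2OC(=O)[C@@H](C)[C@H]2c2cc([C@H]3C[C@H](C)C(=O)O3)n3c2[C@H]1CCCC3 | target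

**Summary**

Total step count: 11. Longest linear sequence: 11 steps (1 → 22).

Steps most likely to fail:

Step 2 (proposed cascade). The vinylpyrrole may oligomerise under acid, or the enol of the keto ester may be too weak a nucleophile for the ester-deactivated azafulvenium ion. Fallback with known chemistry, from 3 back to 7: aqueous HCl in acetone unmasks methyl 1-(5-oxopentyl)-1H-pyrrole-2-carboxylate F1; Sc(OTf)3 in CH2Cl2 closes it by Friedel–Crafts hydroxyalkylation to methyl 9-hydroxy-6,7,8,9-tetrahydro-5H-pyrrolo[1,2-a]azepine-3-carboxylate F2; BF3·OEt2 ionises F2 in the presence of ethyl (Z)-2-[(trimethylsilyl)oxy]pent-2-enoate F3 (from 4, Me3SiCl, Et3N) in a Mukaiyama-type SN1 alkylation that gives 6 as an isolated compound; TsOH in toluene with removal of water then closes 6 to 7.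

Step 8 (key step). Ionisation of the β-lactone may be followed by hydride shift from C11 or by loss of CO2 instead of the shift of C1. Fallback with known chemistry, from 12 back to 14: the same 1,2-shift is run as an aryl-assisted sulfonate solvolysis. Me3SiCHN2 converts 12 into the methyl ester of 12 F4, MsCl and Et3N give the C12 methanesulfonate of that ester F5, and warming F5 in (CF3)2CHOH with 2,6-lutidine ionises the sulfonate with participation of C1; the ester carbonyl oxygen captures C11 and loses its methyl group, which gives 14.

Step 5 (aldol and resolution). The aldehyde may epimerise at C11 before it is captured, or the two diastereomeric adducts may be hard to separate. Fallback, from 9 back to 13: a catalytic asymmetric ketene–aldehyde [2+2] cycloaddition (propanoyl chloride, iPr2NEt, LiClO4, O-trimethylsilylquinidine or its quinine pseudoenantiomer, whichever gives the (12R,13S) cis-lactone, CH2Cl2/Et2O, −78 °C) makes the β-lactone directly and skips 11 and 12; this fallback makes no new compound (F0).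

**Further compounds**

F1 | step 2 | methyl 1-(5-oxopentyl)-1H-pyrrole-2-carboxylate | COC(=O)c1cccn1CCCCC=O
F2 | step 2 | methyl 9-hydroxy-6,7,8,9-tetrahydro-5H-pyrrolo[1,2-a]azepine-3-carboxylate (racemic) | COC(=O)c1ccc2C(O)CCCCn12
F3 | step 2 | ethyl (Z)-2-[(trimethylsilyl)oxy]pent-2-enoate | CC/C=C(\O[Si](C)(C)C)C(=O)OCC
F4 | step 8 | methyl ester of 12 | CC[C@H]1[C@@H]([C@@H](O)[C@H](C)C(=O)OC)c2cc(C(=O)OC)n3c2[C@H]1CCCC3
F5 | step 8 | C12 methanesulfonate of F4 | CC[C@H]1[C@@H]([C@@H](OS(C)(=O)=O)[C@H](C)C(=O)OC)c2cc(C(=O)OC)n3c2[C@H]1CCCC3
F0 | step 5 | none | none
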